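## Retrosynthetic overview

1. Ring order: the carbocycle is made first, as 2,5-dimethyl-1,4-benzoquinone (cyclodimerisation of butane-2,3-dione). The dihydropyran ring is closed last.
2. Final O–C8a closure: the tertiary OH of β-tocopherolquinone adds to the flanking quinone carbonyl (mixed ketal), then reductive aromatisation. The C2–O bond is never broken, so C2 is retained.
3. Key bond C4–C4a: radical-chain C–H alkylation of the quinone by the primary alkyl radical from anti-Markovnikov hydroboration of unprotected (3R,7R,11R)-isophytol.
4. C2 stereocentre: catalytic asymmetric Corey–Chaykovsky epoxidation of (6R,10R)-phytone, then one-carbon sulfonium-ylide homologation to the vinyl carbinol.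
5. C4′/C8′ stereocentres: chiral pool. Two iterative Cu-catalysed Grignard couplings with (R)-1,4-dibromo-2-methylbutane, then Cu-catalysed 1,4-addition to methyl vinyl ketone.

Assumption 1: (R)-2-methylbutane-1,4-diol is commercial in ≥98% ee.
Assumption 2: the LLB antipode that gives the (R)-epoxide in step 5 is taken to be (R)-LLB. I have not confirmed the sense; if it is opposite, use (S)-LLB.

## Route

**Step 1**
Reactants: 1, (R)-2-methylbutane-1,4-diol
Product: 2, (R)-1,4-dibromo-2-methylbutane
Conditions: Ph3P·Br2 (2.4 equiv), MeCN, 0 → 60 °C
Reagents that add atoms: triphenylphosphine dibromide (bromine source), BrP(Br)(c1ccccc1)(c1ccccc1)c1ccccc1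
Why: Appel-type double SN2 bromination at two primary carbons; any 3-methyl-THF formed is reopened by the reagent, and no bond to the stereocentre is touched.

**Step 2**
Reactants: 3, 1-bromo-2-methylpropane (as its Grignard reagent); 2, (R)-1,4-dibromo-2-methylbutane (3 equiv, excess recovered)
Product: 4, (R)-1-bromo-2,6-dimethylheptane
Conditions: 3, Mg, THF; add to 2, Li2CuCl4 (3 mol%), THF/NMP, −20 → 0 °C
Reagents that add atoms: none
Why: Kochi Cu-catalysed Grignard–alkyl bromide coupling; the unbranched CH2Br of 2 reacts far faster than the β-branched CH2Br next to the stereocentre, which survives as the next Grignard precursor. The stereocentre is a spectator.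

**Step 3**
Reactants: 4, (R)-1-bromo-2,6-dimethylheptane (as its Grignard reagent); 2 (3 equiv, excess recovered)
Product: 5, (2R,6R)-1-bromo-2,6,10-trimethylundecane
Conditions: 4, Mg, THF, 40 °C; add to 2, Li2CuCl4 (3 mol%), THF/NMP, −20 → 0 °C
Reagents that add atoms: none
Why: second Kochi coupling with the same steric discrimination; it installs the second methyl stereocentre (future C4′) from the chiral pool with no bond to either stereocentre broken.

**Step 4**
Reactants: 5 (as its Grignard reagent); 6, but-3-en-2-one (methyl vinyl ketone)
Product: 7, (6R,10R)-6,10,14-trimethylpentadecan-2-one (phytone)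
Conditions: 5, Mg, THF; CuBr·SMe2 (5 mol%), TMSCl, DMPU, THF, −78 °C, then 6; 1 M HCl
Reagents that add atoms: none
Why: TMSCl-accelerated Cu-catalysed conjugate addition of a primary Grignard to an enone; the silyl enol ether is hydrolysed on work-up.

**Step 5**
Reactants: 7, (6R,10R)-6,10,14-trimethylpentadecan-2-one
Product: 8, (R)-2-methyl-2-[(4R,8R)-4,8,12-trimethyltridecyl]oxirane
Conditions: Me2S(O)=CH2 (from Me3S(O)I/NaH, 1.2 equiv), (R)-LLB [La–Li3–tris(binaphthoxide)] (5 mol%), (2,4,6-(MeO)3C6H2)3P=O (5 mol%), 5 Å MS, THF, rt
Reagents that add atoms: dimethylsulfoxonium methylide, C[S+](C)(=O)[CH2-]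
Why: catalytic asymmetric Corey–Chaykovsky epoxidation of a methyl ketone; the catalyst delivers CH2 to the Si face (O > CH2R > CH3), setting the future C2 as R in an expected ~93–96% ee at that centre, with the remote 4R,8R centres as spectators.

**Step 6**
Reactants: 8
Product: 9, (3R,7R,11R)-3,7,11,15-tetramethylhexadec-1-en-3-ol ((R,R,R)-isophytol)
Conditions: Me3S+ I− (4 equiv), n-BuLi (3.9 equiv), THF, −10 °C → rt
Reagents that add atoms: dimethylsulfonium methylide, C[S+](C)[CH2-]
Why: one-carbon homologation of a terminal epoxide to an allylic alcohol: the ylide opens the epoxide at CH2, then ylide-mediated α′,β-elimination of Me2S gives the vinyl group. The C–O bond at the stereocentre is untouched, so R is retained.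

**Step 7**
Reactants: 10, butane-2,3-dione (2 equiv)
Product: 11, 2,5-dimethylcyclohexa-2,5-diene-1,4-dione (2,5-dimethyl-1,4-benzoquinone)
Conditions: 1 M aq NaOH, 0 °C → rt, N2; then 20% H2SO4, steam distillation
Reagents that add atoms: none
Why: classical double aldol cyclodimerisation of biacetyl (CH3 of one molecule onto C=O of the other, twice) to 2,5-dihydroxy-2,5-dimethylcyclohexane-1,4-dione, then double dehydration; modest yield but one step from a bulk chemical.

**Step 8 (key step)**
Reactants: 9, (R,R,R)-isophytol; 11, 2,5-dimethyl-1,4-benzoquinone (2 equiv)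
Product: 12, 3-[(3R,7R,11R)-3-hydroxy-3,7,11,15-tetramethylhexadecyl]-2,5-dimethyl-1,4-benzoquinone (β-tocopherolquinone)
Conditions: catecholborane (2.5 equiv), MeCONMe2 (20 mol%), CH2Cl2, 40 °C; t-BuOH (1.5 equiv); then 11, DMPU, air (cat.), 0 °C → rt; aq FeCl3 work-up
Reagents that add atoms: none (boron is lost)
Why: anti-Markovnikov hydroboration gives the primary B-alkylcatecholborane (the tertiary OH is masked in situ as its borate); its primary alkyl radical adds to the unsubstituted ring carbon of the quinone and the resulting oxygen-centred radical propagates the chain by SH2 at boron (organoborane–quinone reductive alkylation). The two free ring positions are equivalent, the radical is γ to oxygen so no β-elimination occurs, and the carbinol stereocentre is not involved. The oxidative work-up brings all product to the quinone.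

**Step 9**
Reactants: 12, β-tocopherolquinone
Product: 13, (2R,4′R,8′R)-β-tocopherol, i.e. (2R)-2,5,8-trimethyl-2-[(4R,8R)-4,8,12-trimethyltridecyl]chroman-6-ol
Conditions: HC(OMe)3, MeOH, p-TsOH (5 mol%), rt; then L-ascorbic acid (3 equiv), rt, N2 (one pot)
Reagents that add atoms: none
Why: the tertiary OH adds to the only carbonyl ortho to the side chain to give the six-membered mixed ketal (8a-methoxy-β-tocopherone); two-electron reduction expels methoxide and aromatises (quinone-monoketal reductive aromatisation). The carbinol C–O bond is never cleaved, so C2 is formed with retention as R; the methyls end up at C5 and C8 and the OH at C6.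

Stereochemical purity: C4′ and C8′ carry the ee of the diol. The ~2–4% of 2-epimer expected from step 5 can be removed by preparative chiral HPLC of 13 if required.

## Compound list

1 | (R)-2-methylbutane-1,4-diol | OC[C@H](C)CCO | starting material
2 | (R)-1,4-dibromo-2-methylbutane | BrC[C@H](C)CCBr | intermediate
3 | 1-bromo-2-methylpropane | CC(C)CBr | starting material
4 | (R)-1-bromo-2,6-dimethylheptane | BrC[C@H](C)CCCC(C)C | intermediate
5 | (2R,6R)-1-bromo-2,6,10-trimethylundecane | BrC[C@H](C)CCC[C@H](C)CCCC(C)C | intermediate
6 | but-3-en-2-one (methyl vinyl ketone) | CC(=O)C=C | starting material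
7 | (6R,10R)-6,10,14-trimethylpentadecan-2-one | CC(=O)CCC[C@H](C)CCC[C@H](C)CCCC(C)C | intermediate
8 | (R)-2-methyl-2-[(4R,8R)-4,8,12-trimethyltridecyl]oxirane | C[C@]1(CO1)CCC[C@H](C)CCC[C@H](C)CCCC(C)C | intermediate
9 | (3R,7R,11R)-3,7,11,15-tetramethylhexadec-1-en-3-ol | C=C[C@](C)(O)CCC[C@H](C)CCC[C@H](C)CCCC(C)C | intermediate
10 | butane-2,3-dione | CC(=O)C(C)=O | starting material
11 | 2,5-dimethyl-1,4-benzoquinone | CC1=CC(=O)C(C)=CC1=O | intermediate
12 | 3-[(3R,7R,11R)-3-hydroxy-3,7,11,15-tetramethylhexadecyl]-2,5-dimethyl-1,4-benzoquinone | CC1=CC(=O)C(C)=C(CC[C@](C)(O)CCC[C@H](C)CCC[C@H](C)CCCC(C)C)C1=O | intermediate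
13 | (2R,4′R,8′R)-β-tocopherol | Cc1cc(O)c(C)c2c1O[C@](C)(CCC[C@H](C)CCC[C@H](C)CCCC(C)C)CC2 | target

## Summary

Total steps: 9.
Longest linear sequence: 8 (steps 1–6, 8, 9); step 7 is a one-step side branch.

Three steps most likely to fail:

1. **Step 8 (radical quinone alkylation).** Risks are incomplete hydroboration next to the quaternary carbinol, O- versus C-attack on the quinone, and redox scrambling. Fallback: hydroborate/oxidise 9 to the 1,3-diol and make the primary iodide. Generate the same C4 radical under Ni/bipyridine–Zn reductive cross-electrophile coupling with 3-bromo-2,5-dimethyl-1,4-dimethoxybenzene (from 11 by reduction, methylation, bromination), then CAN oxidation to 12.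

2. **Step 3 (and the same issue in step 2): mono-coupling at one of two primary bromides.** Attack at the branched end gives a constitutional isomer that is hard to remove. Fallback: differentiate the ends by leaving group instead of sterics. From (R)-4-methyldihydrofuran-2(3H)-one make (R)-4-chloro-3-methylbutyl tosylate (SOCl2/ZnCl2; LiAlH4; TsCl). The Grignard then couples only at the tosylate, and the chloride is carried forward as the next Grignard precursor.

3. **Step 9 (ketalisation of a doubly flanked quinone carbonyl).** If the ketal does not form, direct reduction gives only the open hydroquinone. Fallback: switch to an invertive closure. Reduce 12 to the hydroquinone and cyclodehydrate with acid, which is reported to proceed with predominant inversion at the carbinol carbon (the course must be verified). Feed this with the (3S)-epimer of 9, made in step 5 with the other LLB antipode.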